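**Strategy.** The upper pyran ring C is disconnected at C4–C4a. Its C4 is a diarylmethine carbon bonded to two phloroglucinol-type rings (upper ring A through C4a, lower ring A through C8) and to the oxygenated C3. The precursor is therefore an open-chain ketone: perbenzylated epigallocatechin gallate acylated at C8 by a (2S,3R)-2-benzyloxy-3-aryl-3-aryloxypropanoyl chain whose aryl ether is the future ring A. Acid makes that ring attack the ketone, closing ring C and giving a C4 cation stabilised by both rings. Hydride added in the same flask enters anti to the C3 benzyloxy and C2 aryl groups and so sets the unusual all-cis (4S) centre.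

Key step: step 10

Remark: the SMILES places the upper 2-aryl, 3-hydroxy and 4-aryl groups all cis, (2R,3R,4S), i.e. an epicatechin unit linked 4α→8 to (−)-epigallocatechin 3-O-gallate (2R,3R); the route is built for this diastereomer.

**Step 1**
Reactants: 1 (−)-epigallocatechin
Product: 2 5,7,3′,4′,5′-penta-O-benzyl-(−)-epigallocatechin
Conditions: BnBr (5.5 equiv), K2CO3, DMF, 0 °C → rt, argon
Reagents that add atoms: benzyl bromide, BrCc1ccccc1
Why: Williamson etherification in which carbonate deprotonates only the five phenols, so the secondary 3-hydroxyl stays free; cold, oxygen-free conditions should suppress C-benzylation and C2 epimerisation through ring opening.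

**Step 2**
Reactants: 2 5,7,3′,4′,5′-penta-O-benzyl-(−)-epigallocatechin
Product: 3 8-bromo-5,7,3′,4′,5′-penta-O-benzyl-(−)-epigallocatechin
Conditions: N-bromosuccinimide (1.0 equiv), CH2Cl2, −78 °C → rt
Reagents that add atoms: N-bromosuccinimide, O=C1CCC(=O)N1Br
Why: Electrophilic aromatic bromination should go to the most electron-rich ring A and there to C8, the position preferred in 5,7-di-O-benzyl flavan-3-ols; the free 3-hydroxyl and the more hindered ring B should not react with one equivalent at low temperature.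

**Step 3**
Reactants: 3 8-bromo-5,7,3′,4′,5′-penta-O-benzyl-(−)-epigallocatechin; 4 3,4,5-tris(benzyloxy)benzoic acid
Product: 5 8-bromo-octa-O-benzyl-(−)-epigallocatechin gallate
Conditions: DCC, DMAP (cat.), CH2Cl2, 0 °C → rt
Reagents that add atoms: none
Why: Steglich esterification acylates the secondary 3-hydroxyl through the O-acylisourea and acylpyridinium without breaking any bond at C3, so both stereocentres and the aryl bromide should be untouched.

**Step 4**
Reactants: 6 (S)-4-benzyloxazolidin-2-one; 7 (benzyloxy)acetyl chloride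
Product: 9 (S)-4-benzyl-3-[(benzyloxy)acetyl]oxazolidin-2-one, via lithium oxazolidinide 8 (not isolated)
Conditions: n-BuLi, THF, −78 °C; then 7, −78 → 0 °C
Reagents that add atoms: none
Why: N-Acylation of the lithiated oxazolidinone with an acid chloride is the standard entry to Evans imides and does not involve the auxiliary stereocentre.

**Step 5**
Reactants: 9 (S)-4-benzyl-3-[(benzyloxy)acetyl]oxazolidin-2-one; 10 3,4-bis(benzyloxy)benzaldehyde
Product: 12 (S)-4-benzyl-3-[(2S,3R)-2-(benzyloxy)-3-[3,4-bis(benzyloxy)phenyl]-3-hydroxypropanoyl]oxazolidin-2-one, via dibutylboron (Z)-enolate 11 (not isolated)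
Conditions: Bu2BOTf, Et3N, CH2Cl2, −78 → 0 °C; then 10, −78 → 0 °C; pH 7 buffer/MeOH work-up
Reagents that add atoms: none
Why: Evans syn-aldol reaction: the (Z)-boron enolate reacts through a chair Zimmerman–Traxler transition state on the face opposite the auxiliary benzyl group, which should set (2S) at the benzyloxy carbon and (3R) at the carbinol carbon (syn), the centres that become C3 and C2 of the upper unit.

**Step 6**
Reactants: 12 syn-aldol imide
Product: 13 (2S,3R)-2-(benzyloxy)-3-[3,4-bis(benzyloxy)phenyl]-3-hydroxy-N-methoxy-N-methylpropanamide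
Conditions: MeNHOMe·HCl, AlMe3, THF/CH2Cl2, −20 → 0 °C; aq. HCl work-up
Reagents that add atoms: N,O-dimethylhydroxylamine hydrochloride, CNOC.Cl
Why: Aluminium amide transamidation (Weinreb amide formation) of a β-hydroxy imide is directed to the exocyclic carbonyl by the aluminium alkoxide of the free hydroxyl and should release the auxiliary without touching either stereocentre.

**Step 7**
Reactants: 14 [3,5-bis(benzyloxy)phenyl]boronic acid
Product: 15 potassium [3,5-bis(benzyloxy)phenyl]trifluoroborate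
Conditions: KHF2, MeOH/H2O, rt
Reagents that add atoms: potassium hydrogen difluoride, [K+].[F-].F
Why: Boronic acids are converted by KHF2 into air-stable potassium trifluoroborates, the boron form best suited to copper-catalysed etherification of aliphatic alcohols.

**Step 8**
Reactants: 13 β-hydroxy Weinreb amide; 15 potassium [3,5-bis(benzyloxy)phenyl]trifluoroborate
Product: 16 (2S,3R)-2-(benzyloxy)-3-[3,4-bis(benzyloxy)phenyl]-3-[3,5-bis(benzyloxy)phenoxy]-N-methoxy-N-methylpropanamide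
Conditions: Cu(OAc)2·H2O (10 mol %), DMAP (20 mol %), 4 Å MS, O2 (1 atm), CH2Cl2, rt
Reagents that add atoms: none
Why: Chan–Lam-type oxidative coupling forms the O–aryl bond at the arene, so the benzylic C–O bond is never broken and the (3R) centre should be retained; the neutral room-temperature conditions avoid retro-aldol cleavage and ionisation of the electron-rich benzylic position.

**Step 9**
Reactants: 5 8-bromo-octa-O-benzyl-(−)-epigallocatechin gallate; 16 aryl ether Weinreb amide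
Product: 19 8-[(2S,3R)-2-(benzyloxy)-3-[3,4-bis(benzyloxy)phenyl]-3-[3,5-bis(benzyloxy)phenoxy]propanoyl]-octa-O-benzyl-(−)-epigallocatechin gallate (open-chain ketone), via 8-lithio arene 17 (not isolated), via tetrahedral lithium adduct 18 (not isolated)
Conditions: n-BuLi (1.0 equiv), THF, −100 °C, 5 min; then 16, −100 → −40 °C; aq. NH4Cl
Reagents that add atoms: none
Why: Bromine–lithium exchange at −100 °C (Parham-type conditions) should be faster than addition of n-BuLi to the hindered, electron-rich gallate ester, and the 2,6-dialkoxyaryllithium acylates the Weinreb amide through the chelated adduct 18, which gives the ketone only on work-up and so prevents over-addition; neither chain stereocentre is touched.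

**Step 10**
Reactants: 19 open-chain ketone
Product: 22 trideca-O-benzyl ether of 23 (all twelve phenols plus the upper 3-OH benzylated; upper ring C all-cis 2R,3R,4S), via tertiary flavan-4-ol 20 (not isolated), via flavan-4-ylium trifluoroacetate 21 (not isolated)
Conditions: CF3CO2H (20 equiv), CH2Cl2 (0.01 M), −20 → 0 °C; then Bu3SnH (3 equiv), −20 → 0 °C
Reagents that add atoms: none
Why: CF3CO2H protonates the C4 ketone and the ortho carbon (future C4a) of the tethered 3,5-bis(benzyloxy)phenyl ether attacks it in an intramolecular Friedel–Crafts hydroxyalkylation, a six-membered closure that is 6-exo-trig at the carbonyl and closes ring C as carbinol 20, which ionises at once to cation 21, stabilised by upper ring A and lower ring A. The closest known reaction type is the reductive Friedel–Crafts alkylation of arenes with ketones (acid cyclodehydration of β-aryloxy ketones followed by ionic hydrogenation of the benzylic cation with a tin or silicon hydride). The new C4 centre is controlled by the C2 and C3 centres from step 5: in the half-chair cation the 3-benzyloxy group is pseudo-axial and cis to the 2-aryl group, so Bu3SnH should deliver hydride to the opposite face and the lower unit ends cis to both (4S, all-cis). Regioselectivity is secured by symmetry (both ortho positions of the ether ring are equivalent, the para position cannot reach) and by the far higher nucleophilicity of this ring compared with ring B, whose attack would give a five-membered ring. Chemoselectivity (ring closure before reduction) is secured by adding the hydride only after the ketone has cyclised, and low temperature keeps β-elimination of the aryloxy group and C3 epimerisation through the 3-ene slow.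

**Step 11**
Reactants: 22 trideca-O-benzyl ether
Product: 23 target
Conditions: H2 (1 atm), Pd(OH)2/C, THF/MeOH/H2O, rt
Reagents that add atoms: none
Why: Hydrogenolysis of the thirteen benzyl ethers is the standard last step for benzyl-protected flavan-3-ol oligomers and should leave the gallate ester, the C2–O1 benzylic ether bonds and the diarylmethine C4 intact.

**Compound list**

1 | (−)-epigallocatechin (2R,3R) | O[C@@H]1Cc2c(O)cc(O)cc2O[C@@H]1c1cc(O)c(O)c(O)c1 | starting material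
2 | 5,7,3′,4′,5′-penta-O-benzyl-(−)-epigallocatechin | O[C@@H]1Cc2c(OCc3ccccc3)cc(OCc3ccccc3)cc2O[C@@H]1c1cc(OCc2ccccc2)c(OCc2ccccc2)c(OCc2ccccc2)c1 | intermediate
3 | 8-bromo-5,7,3′,4′,5′-penta-O-benzyl-(−)-epigallocatechin | O[C@@H]1Cc2c(OCc3ccccc3)cc(OCc3ccccc3)c(Br)c2O[C@@H]1c1cc(OCc2ccccc2)c(OCc2ccccc2)c(OCc2ccccc2)c1 | intermediate
4 | 3,4,5-tris(benzyloxy)benzoic acid | OC(=O)c1cc(OCc2ccccc2)c(OCc2ccccc2)c(OCc2ccccc2)c1 | starting material
5 | 8-bromo-octa-O-benzyl-(−)-epigallocatechin gallate | O=C(O[C@@H]1Cc2c(OCc3ccccc3)cc(OCc3ccccc3)c(Br)c2O[C@@H]1c1cc(OCc2ccccc2)c(OCc2ccccc2)c(OCc2ccccc2)c1)c1cc(OCc2ccccc2)c(OCc2ccccc2)c(OCc2ccccc2)c1 | intermediate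
6 | (S)-4-benzyloxazolidin-2-one | O=C1OC[C@H](Cc2ccccc2)N1 | starting material
7 | (benzyloxy)acetyl chloride | ClC(=O)COCc1ccccc1 | starting material
8 | lithium (S)-4-benzyl-2-oxooxazolidin-3-ide | [Li+].O=C1OC[C@H](Cc2ccccc2)[N-]1 | intermediate
9 | (S)-4-benzyl-3-[(benzyloxy)acetyl]oxazolidin-2-one | O=C1OC[C@H](Cc2ccccc2)N1C(=O)COCc1ccccc1 | intermediate
10 | 3,4-bis(benzyloxy)benzaldehyde | O=Cc1ccc(OCc2ccccc2)c(OCc2ccccc2)c1 | starting material
11 | dibutylboron (Z)-enolate of 9 | O=C1OC[C@H](Cc2ccccc2)N1/C(OB(CCCC)CCCC)=C/OCc1ccccc1 | intermediate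
12 | (S)-4-benzyl-3-[(2S,3R)-2-(benzyloxy)-3-[3,4-bis(benzyloxy)phenyl]-3-hydroxypropanoyl]oxazolidin-2-one | O=C1OC[C@H](Cc2ccccc2)N1C(=O)[C@@H](OCc1ccccc1)[C@H](O)c1ccc(OCc2ccccc2)c(OCc2ccccc2)c1 | intermediate
13 | (2S,3R)-2-(benzyloxy)-3-[3,4-bis(benzyloxy)phenyl]-3-hydroxy-N-methoxy-N-methylpropanamide | CON(C)C(=O)[C@@H](OCc1ccccc1)[C@H](O)c1ccc(OCc2ccccc2)c(OCc2ccccc2)c1 | intermediate
14 | [3,5-bis(benzyloxy)phenyl]boronic acid | OB(O)c1cc(OCc2ccccc2)cc(OCc2ccccc2)c1 | starting material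
15 | potassium [3,5-bis(benzyloxy)phenyl]trifluoroborate | [K+].F[B-](F)(F)c1cc(OCc2ccccc2)cc(OCc2ccccc2)c1 | intermediate
16 | (2S,3R)-2-(benzyloxy)-3-[3,4-bis(benzyloxy)phenyl]-3-[3,5-bis(benzyloxy)phenoxy]-N-methoxy-N-methylpropanamide | CON(C)C(=O)[C@@H](OCc1ccccc1)[C@H](Oc1cc(OCc2ccccc2)cc(OCc2ccccc2)c1)c1ccc(OCc2ccccc2)c(OCc2ccccc2)c1 | intermediate
17 | 8-lithio-octa-O-benzyl-(−)-epigallocatechin gallate | O=C(O[C@@H]1Cc2c(OCc3ccccc3)cc(OCc3ccccc3)c([Li])c2O[C@@H]1c1cc(OCc2ccccc2)c(OCc2ccccc2)c(OCc2ccccc2)c1)c1cc(OCc2ccccc2)c(OCc2ccccc2)c(OCc2ccccc2)c1 | intermediate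
18 | tetrahedral lithium alkoxide from 17 and 16 (hemiaminal carbon undefined) | O=C(O[C@@H]1Cc2c(OCc3ccccc3)cc(OCc3ccccc3)c(C([O-])(N(C)OC)[C@@H](OCc3ccccc3)[C@H](Oc3cc(OCc4ccccc4)cc(OCc4ccccc4)c3)c3ccc(OCc4ccccc4)c(OCc4ccccc4)c3)c2O[C@@H]1c1cc(OCc2ccccc2)c(OCc2ccccc2)c(OCc2ccccc2)c1)c1cc(OCc2ccccc2)c(OCc2ccccc2)c(OCc2ccccc2)c1.[Li+] | intermediate
19 | 8-[(2S,3R)-2-(benzyloxy)-3-[3,4-bis(benzyloxy)phenyl]-3-[3,5-bis(benzyloxy)phenoxy]propanoyl]-octa-O-benzyl-(−)-epigallocatechin gallate | O=C(O[C@@H]1Cc2c(OCc3ccccc3)cc(OCc3ccccc3)c(C(=O)[C@@H](OCc3ccccc3)[C@H](Oc3cc(OCc4ccccc4)cc(OCc4ccccc4)c3)c3ccc(OCc4ccccc4)c(OCc4ccccc4)c3)c2O[C@@H]1c1cc(OCc2ccccc2)c(OCc2ccccc2)c(OCc2ccccc2)c1)c1cc(OCc2ccccc2)c(OCc2ccccc2)c(OCc2ccccc2)c1 | intermediate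
20 | ring-closed tertiary flavan-4-ol (C4 configuration undefined) | O=C(O[C@@H]1Cc2c(OCc5ccccc5)cc(OCc5ccccc5)c(C3(O)c4c(OCc5ccccc5)cc(OCc5ccccc5)cc4O[C@H](c4ccc(OCc5ccccc5)c(OCc5ccccc5)c4)[C@@H]3OCc3ccccc3)c2O[C@@H]1c1cc(OCc2ccccc2)c(OCc2ccccc2)c(OCc2ccccc2)c1)c1cc(OCc2ccccc2)c(OCc2ccccc2)c(OCc2ccccc2)c1 | intermediate
21 | 4-aryl-flavan-4-ylium trifluoroacetate | O=C(O[C@@H]1Cc2c(OCc5ccccc5)cc(OCc5ccccc5)c([C+]3c4c(OCc5ccccc5)cc(OCc5ccccc5)cc4O[C@H](c4ccc(OCc5ccccc5)c(OCc5ccccc5)c4)[C@@H]3OCc3ccccc3)c2O[C@@H]1c1cc(OCc2ccccc2)c(OCc2ccccc2)c(OCc2ccccc2)c1)c1cc(OCc2ccccc2)c(OCc2ccccc2)c(OCc2ccccc2)c1.[O-]C(=O)C(F)(F)F | intermediate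
22 | trideca-O-benzyl ether of 23 (upper ring C all-cis) | O=C(O[C@@H]1Cc2c(OCc5ccccc5)cc(OCc5ccccc5)c([C@@H]3c4c(OCc5ccccc5)cc(OCc5ccccc5)cc4O[C@H](c4ccc(OCc5ccccc5)c(OCc5ccccc5)c4)[C@@H]3OCc3ccccc3)c2O[C@@H]1c1cc(OCc2ccccc2)c(OCc2ccccc2)c(OCc2ccccc2)c1)c1cc(OCc2ccccc2)c(OCc2ccccc2)c(OCc2ccccc2)c1 | intermediate
23 | target | O=C(O[C@@H]1Cc2c(O)cc(O)c([C@@H]3c4c(O)cc(O)cc4O[C@H](c4ccc(O)c(O)c4)[C@@H]3O)c2O[C@@H]1c1cc(O)c(O)c(O)c1)c1cc(O)c(O)c(O)c1 | target

**Step count.** Total: 11 steps. Longest linear sequence: 7 steps (steps 4, 5, 6, 8, 9, 10, 11).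

**Steps most likely to fail**

Step 10. The ketone may lose the β-aryloxy group by acid-promoted elimination before the arene attacks. The C4 cation may also equilibrate with the 3-ene and erode the C3 configuration before hydride arrives. The fallback reverses the order in which the two aryl–C4 bonds are made. It sets out from bromide 5 and commercial (−)-epicatechin and comes back at carbinol 20. (−)-Epicatechin is perbenzylated (NaH, BnBr, DMF) to 3,5,7,3′,4′-penta-O-benzylepicatechin F1. This is oxidised at C4 with DDQ in wet CH2Cl2 to 4β-hydroxy-penta-O-benzylepicatechin F2, and then with Pr4N[RuO4] and N-methylmorpholine N-oxide to cis-penta-O-benzyl-flavan-4-one F3. Aryllithium 17, made from 5 as in step 9, should add to the ketone of F3 (THF, −78 °C) to give 20. The second half of step 10 (CF3CO2H, Bu3SnH) then gives 22.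

Step 9. The aryllithium may attack the gallate ester, or it may deprotonate the amide α to the carbonyl with loss of aryloxide, instead of acylating. The fallback keeps the ester out of the organometallic step by installing it afterwards. It sets out from bromo alcohol 3 and comes back at 22. Alcohol 3 is silylated (TBSOTf, 2,6-lutidine, CH2Cl2) to its 3-O-tert-butyldimethylsilyl ether F4. Lithiation and acylation with 16 as in step 9 should give silyl-protected ketone F5. The conditions of step 10 should cyclise and reduce it to silyl-protected all-cis dimer F6. Bu4NF frees lower-unit 3-alcohol F7, which is esterified with acid 4 (DCC, DMAP, CH2Cl2) to give 22.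

Step 8. Etherification of the hindered secondary benzylic alcohol may be slow, with competing oxidation of the alcohol or loss of the borate by protodeboronation and homocoupling. The fallback forms the C–O bond at the benzylic carbon by epoxide opening instead. It sets out from aldehyde 10 and comes back at 16. Ando olefination (ethyl (diphenoxyphosphoryl)acetate, NaH, THF, −78 °C) should give ethyl (Z)-3-[3,4-bis(benzyloxy)phenyl]acrylate F8. Jacobsen epoxidation (NaOCl, (S,S)-(salen)MnCl, the chloro complex of trivalent manganese with N,N′-bis(3,5-di-tert-butylsalicylidene)cyclohexane-1,2-diamine) should give ethyl cis-(2S,3S)-3-[3,4-bis(benzyloxy)phenyl]glycidate F9. 3,5-Bis(benzyloxy)phenol with Cs2CO3 in DMF should open it at the benzylic carbon with inversion to ethyl (2S,3R)-3-aryl-3-aryloxy-2-hydroxypropanoate F10. Benzylation (BnBr, Ag2O) gives ethyl (2S,3R)-2-benzyloxy-3-aryl-3-aryloxypropanoate F11. MeNHOMe·HCl with i-PrMgCl (THF, −20 °C) converts the ester into Weinreb amide 16.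

**Further compounds**

F1 | step 10 | 3,5,7,3′,4′-penta-O-benzyl-(−)-epicatechin | O(Cc1ccccc1)[C@@H]1Cc2c(OCc3ccccc3)cc(OCc3ccccc3)cc2O[C@@H]1c1ccc(OCc2ccccc2)c(OCc2ccccc2)c1
F2 | step 10 | 4β-hydroxy-3,5,7,3′,4′-penta-O-benzylepicatechin (3,4-trans) | O[C@H]1c2c(OCc3ccccc3)cc(OCc3ccccc3)cc2O[C@H](c2ccc(OCc3ccccc3)c(OCc3ccccc3)c2)[C@@H]1OCc1ccccc1
F3 | step 10 | (2R,3S)-cis-3,5,7-tris(benzyloxy)-2-[3,4-bis(benzyloxy)phenyl]chroman-4-one | O=C1c2c(OCc3ccccc3)cc(OCc3ccccc3)cc2O[C@H](c2ccc(OCc3ccccc3)c(OCc3ccccc3)c2)[C@@H]1OCc1ccccc1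
F4 | step 9 | 3-O-tert-butyldimethylsilyl ether of 3 | CC(C)(C)[Si](C)(C)O[C@@H]1Cc2c(OCc3ccccc3)cc(OCc3ccccc3)c(Br)c2O[C@@H]1c1cc(OCc2ccccc2)c(OCc2ccccc2)c(OCc2ccccc2)c1
F5 | step 9 | 8-[(2S,3R)-2-(benzyloxy)-3-[3,4-bis(benzyloxy)phenyl]-3-[3,5-bis(benzyloxy)phenoxy]propanoyl]-penta-O-benzyl-3-O-TBS-epigallocatechin | CC(C)(C)[Si](C)(C)O[C@@H]1Cc2c(OCc3ccccc3)cc(OCc3ccccc3)c(C(=O)[C@@H](OCc3ccccc3)[C@H](Oc3cc(OCc4ccccc4)cc(OCc4ccccc4)c3)c3ccc(OCc4ccccc4)c(OCc4ccccc4)c3)c2O[C@@H]1c1cc(OCc2ccccc2)c(OCc2ccccc2)c(OCc2ccccc2)c1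
F6 | step 9 | deca-O-benzyl all-cis dimer with lower 3-O-TBS | CC(C)(C)[Si](C)(C)O[C@@H]1Cc2c(OCc5ccccc5)cc(OCc5ccccc5)c([C@@H]3c4c(OCc5ccccc5)cc(OCc5ccccc5)cc4O[C@H](c4ccc(OCc5ccccc5)c(OCc5ccccc5)c4)[C@@H]3OCc3ccccc3)c2O[C@@H]1c1cc(OCc2ccccc2)c(OCc2ccccc2)c(OCc2ccccc2)c1
F7 | step 9 | deca-O-benzyl all-cis dimer with free lower 3-OH | O[C@@H]1Cc2c(OCc5ccccc5)cc(OCc5ccccc5)c([C@@H]3c4c(OCc5ccccc5)cc(OCc5ccccc5)cc4O[C@H](c4ccc(OCc5ccccc5)c(OCc5ccccc5)c4)[C@@H]3OCc3ccccc3)c2O[C@@H]1c1cc(OCc2ccccc2)c(OCc2ccccc2)c(OCc2ccccc2)c1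
F8 | step 8 | ethyl (Z)-3-[3,4-bis(benzyloxy)phenyl]acrylate | CCOC(=O)/C=C\c1ccc(OCc2ccccc2)c(OCc2ccccc2)c1
F9 | step 8 | ethyl cis-(2S,3S)-3-[3,4-bis(benzyloxy)phenyl]oxirane-2-carboxylate | CCOC(=O)[C@H]1O[C@H]1c1ccc(OCc2ccccc2)c(OCc2ccccc2)c1
F10 | step 8 | ethyl (2S,3R)-3-[3,4-bis(benzyloxy)phenyl]-3-[3,5-bis(benzyloxy)phenoxy]-2-hydroxypropanoate | CCOC(=O)[C@@H](O)[C@H](Oc1cc(OCc2ccccc2)cc(OCc2ccccc2)c1)c1ccc(OCc2ccccc2)c(OCc2ccccc2)c1
F11 | step 8 | ethyl (2S,3R)-2-(benzyloxy)-3-[3,4-bis(benzyloxy)phenyl]-3-[3,5-bis(benzyloxy)phenoxy]propanoate | CCOC(=O)[C@@H](OCc1ccccc1)[C@H](Oc1cc(OCc2ccccc2)cc(OCc2ccccc2)c1)c1ccc(OCc2ccccc2)c(OCc2ccccc2)c1
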